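**Plan**

- Retrosynthetic cuts, in order: (a) the four C–H bonds at C4, C3a, C6a and C6, so the tetrahydrofuran ring (O5, C4, C3a, C6a, C6) goes back to an aromatic furan; (b) the C6–catechol bond (Negishi); (c) the lactone O2–C1 bond and C3–H (ketone reduction with ring closure); (d) the C3–syringyl bond (acylation).
- Forward: the furan ring is bought as dimethyl furan-3,4-dicarboxylate and desymmetrised; the syringyl ketone is attached; the lactone ring closes on the furan 3,4-bond; the catechol ring is attached at C6; the furan is saturated last; the phenols are freed.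
- Stereochemistry: C3 comes from a catalyst-controlled transfer hydrogenation; C3a, C6a and C6 are relayed from C3 in one face-selective syn hydrogenation.
- Enabling feature: in the target, H-3, H-3a, H-6a and H-6 all lie on the convex face of the cis-fused lactone/tetrahydrofuran bicycle (both aryl groups endo). The three stereocentres of the tetrahydrofuran ring are therefore the all-syn hydrogenation pattern of a flat furan, and the C3 aryl of the lactone ring covers the other face of the planar furo[3,4-c]furanone precursor.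
- Exo-selective routes (aldol/cyclisation, C–H insertion, cycloaddition to a butenolide) would work against this hindered isomer; here it is the kinetic product.

Key step: step 7

Assumption: the target is read as the all-cis (3S,3aS,6S,6aR) isomer; the sense of the transfer hydrogenation in step 4 is assigned from the usual model (unhindered conjugated aryl in the aryl pocket), and the (R,R) catalyst would be used if the sense proved opposite.

**Route**

Step 1
Reactants: 1 dimethyl furan-3,4-dicarboxylate
Product: 2 4-(methoxycarbonyl)furan-3-carboxylic acid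
Conditions: aq NaOH (1.0 equiv), THF, 0 °C; then aq HCl to pH 2
Reagents that add atoms: sodium hydroxide, [Na+].[OH-]
Why: Selective monohydrolysis of a symmetric diester should stop after one ester because the carboxylate formed deactivates its neighbour, and the symmetry of 1 removes any regiochemical question.

Step 2
Reactants: 3 4-bromo-2,6-dimethoxyphenol
Product: 4 (4-bromo-2,6-dimethoxyphenoxy)(tert-butyl)dimethylsilane
Conditions: TBSCl, imidazole, DMF, rt to 40 °C
Reagents that add atoms: tert-butyldimethylsilyl chloride, CC(C)(C)[Si](C)(C)Cl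
Why: Standard O-silylation; the aryl silyl ether should survive the organometallic steps and the hydrogenation and can be removed at the end with buffered fluoride, without acid or base.

Step 3
Reactants: 2 4-(methoxycarbonyl)furan-3-carboxylic acid; 4 (4-bromo-2,6-dimethoxyphenoxy)(tert-butyl)dimethylsilane
Product: 7 methyl 4-[4-(tert-butyldimethylsilyloxy)-3,5-dimethoxybenzoyl]furan-3-carboxylate, via acid chloride 5 (not isolated), via arylzinc chloride 6 (not isolated)
Conditions: 2, (COCl)2, cat. DMF, CH2Cl2, 0 °C to rt, evaporate; 4, Mg, LiCl, ZnCl2, THF, rt; then combine, Pd(PPh3)4 (3 mol%), THF, 0 °C to rt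
Reagents that add atoms: none
Why: Negishi acylation of an acid chloride with an arylzinc should give the ketone cleanly, because the organozinc adds neither to the product ketone nor to the neighbouring methyl ester.

Step 4
Reactants: 7 methyl 4-[4-(tert-butyldimethylsilyloxy)-3,5-dimethoxybenzoyl]furan-3-carboxylate
Product: 9 (3R)-3-[4-(tert-butyldimethylsilyloxy)-3,5-dimethoxyphenyl]-1H,3H-furo[3,4-c]furan-1-one, via hydroxy ester 8 (not isolated)
Conditions: RuCl[(S,S)-TsDPEN](p-cymene) (1 mol%), HCO2H/Et3N (5:2), EtOAc, 40 °C; then cat. DBU, toluene, 50 °C to complete ring closure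
Reagents that add atoms: none
Why: Noyori–Ikariya asymmetric transfer hydrogenation of a diaryl-type ketone, in which the unhindered conjugated syringyl ring should take the aryl pocket and the furyl ring twisted by its ortho ester the other site, should give the (R)-carbinol, which closes onto the neighbouring ester by 5-exo-trig acyl substitution as in the known reduction/lactonization of 2-acylbenzoates to phthalides.

Step 5
Reactants: 10 4-bromobenzene-1,2-diol
Product: 11 4-bromo-1,2-bis(tert-butyldimethylsilyloxy)benzene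
Conditions: TBSCl (2.3 equiv), imidazole, DMF, rt
Reagents that add atoms: tert-butyldimethylsilyl chloride, CC(C)(C)[Si](C)(C)Cl
Why: Standard double O-silylation of a catechol, with the same protecting group as in 4 so that one final operation frees all three phenols.

Step 6
Reactants: 9 (3R)-3-[4-(tert-butyldimethylsilyloxy)-3,5-dimethoxyphenyl]-1H,3H-furo[3,4-c]furan-1-one; 11 4-bromo-1,2-bis(tert-butyldimethylsilyloxy)benzene
Product: 14 (3R)-6-[3,4-bis(tert-butyldimethylsilyloxy)phenyl]-3-[4-(tert-butyldimethylsilyloxy)-3,5-dimethoxyphenyl]-1H,3H-furo[3,4-c]furan-1-one, via furylmagnesium chloride 12 (not isolated), via furylzinc chloride 13 (not isolated)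
Conditions: TMPMgCl·LiCl (1.2 equiv), THF, −40 °C; ZnCl2 (1.3 equiv), −40 °C to rt; 11, Pd(OAc)2 (2 mol%), SPhos (4 mol%), THF, 50 °C
Reagents that add atoms: none
Why: Carbonyl-directed magnesiation with a non-nucleophilic amide base should occur at C6–H (alpha to the furan oxygen and ortho to the lactone C=O, the most acidic and only coordinated C–H), and transmetalation to zinc followed by Negishi coupling should form the C6–aryl bond without touching C3.

Step 7
Reactants: 14 (3R)-6-[3,4-bis(tert-butyldimethylsilyloxy)phenyl]-3-[4-(tert-butyldimethylsilyloxy)-3,5-dimethoxyphenyl]-1H,3H-furo[3,4-c]furan-1-one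
Product: 15 (3S,3aS,6S,6aR)-6-[3,4-bis(tert-butyldimethylsilyloxy)phenyl]-3-[4-(tert-butyldimethylsilyloxy)-3,5-dimethoxyphenyl]tetrahydro-1H,3H-furo[3,4-c]furan-1-one
Conditions: H2 (20 bar), 5% Rh/Al2O3, EtOAc, rt; stopped after uptake of 2 equiv H2
Reagents that add atoms: none
Why: Heterogeneous hydrogenation should add two H2 suprafacially to the furan carbons C4, C3a, C6a and C6 while the ring lies flat on rhodium, the closest known reaction type being the all-cis hydrogenation of polysubstituted arylfurans and furan-3-carboxylates over Rh or Ru. No ring is closed: the aromatic furan ring becomes the tetrahydrofuran ring and the planar furan-lactone becomes the cis-fused 3,7-dioxabicyclo[3.3.0]octan-2-one. The C3 aryl group stands over one face of the flat bicycle, so adsorption and hydrogen delivery should take place on the C3–H face and place H-3a, H-6a and H-6 cis to H-3, which sets C3a (S), C6a (R) and C6 (S) from C3 alone and leaves both aryl groups endo (the C3 descriptor changes from R to S only through a change in CIP priorities). The step needs face selectivity (secured by the C3 aryl), complete reduction of the tetrasubstituted push–pull C6=C6a bond (helped by the strain of a lactone fused on the furan 3,4-bond and by syn delivery without desorption) and chemoselectivity against benzylic C–O hydrogenolysis and arene saturation (rhodium instead of palladium in neutral EtOAc; electron-rich arenes shielded by silyl groups).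

Step 8
Reactants: 15 (3S,3aS,6S,6aR)-6-[3,4-bis(tert-butyldimethylsilyloxy)phenyl]-3-[4-(tert-butyldimethylsilyloxy)-3,5-dimethoxyphenyl]tetrahydro-1H,3H-furo[3,4-c]furan-1-one
Product: 16 (3S,3aS,6S,6aR)-6-(3,4-dihydroxyphenyl)-3-(4-hydroxy-3,5-dimethoxyphenyl)tetrahydro-1H,3H-furo[3,4-c]furan-1-one (CNP0224550.1)
Conditions: TBAF (3.3 equiv), AcOH (3.3 equiv), THF, 0 °C to rt
Reagents that add atoms: none
Why: Fluoride cleavage of the three aryl silyl ethers under acetic acid buffering should free the phenols without forming phenoxides, which could open the benzylic C–O bonds through quinone methides, and without acid that could epimerise the endo benzylic centres.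

**Compound list**

1 | dimethyl furan-3,4-dicarboxylate | COC(=O)c1cocc1C(=O)OC | starting material
2 | 4-(methoxycarbonyl)furan-3-carboxylic acid | COC(=O)c1cocc1C(=O)O | intermediate
3 | 4-bromo-2,6-dimethoxyphenol | COc1cc(Br)cc(OC)c1O | starting material
4 | (4-bromo-2,6-dimethoxyphenoxy)(tert-butyl)dimethylsilane | COc1cc(Br)cc(OC)c1O[Si](C)(C)C(C)(C)C | intermediate
5 | methyl 4-(chlorocarbonyl)furan-3-carboxylate | COC(=O)c1cocc1C(=O)Cl | intermediate
6 | [4-(tert-butyldimethylsilyloxy)-3,5-dimethoxyphenyl]zinc chloride | COc1cc([Zn]Cl)cc(OC)c1O[Si](C)(C)C(C)(C)C | intermediate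
7 | methyl 4-[4-(tert-butyldimethylsilyloxy)-3,5-dimethoxybenzoyl]furan-3-carboxylate | COC(=O)c1cocc1C(=O)c1cc(OC)c(O[Si](C)(C)C(C)(C)C)c(OC)c1 | intermediate
8 | methyl 4-[(R)-[4-(tert-butyldimethylsilyloxy)-3,5-dimethoxyphenyl](hydroxy)methyl]furan-3-carboxylate | COC(=O)c1cocc1[C@H](O)c1cc(OC)c(O[Si](C)(C)C(C)(C)C)c(OC)c1 | intermediate
9 | (3R)-3-[4-(tert-butyldimethylsilyloxy)-3,5-dimethoxyphenyl]-1H,3H-furo[3,4-c]furan-1-one | COc1cc([C@H]2OC(=O)c3cocc32)cc(OC)c1O[Si](C)(C)C(C)(C)C | intermediate
10 | 4-bromobenzene-1,2-diol | Oc1ccc(Br)cc1O | starting material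
11 | 4-bromo-1,2-bis(tert-butyldimethylsilyloxy)benzene | CC(C)(C)[Si](C)(C)Oc1ccc(Br)cc1O[Si](C)(C)C(C)(C)C | intermediate
12 | (3R)-6-(chloromagnesio) derivative of 9 | COc1cc([C@H]2OC(=O)c3c([Mg]Cl)occ32)cc(OC)c1O[Si](C)(C)C(C)(C)C | intermediate
13 | (3R)-6-(chlorozincio) derivative of 9 | COc1cc([C@H]2OC(=O)c3c([Zn]Cl)occ32)cc(OC)c1O[Si](C)(C)C(C)(C)C | intermediate
14 | (3R)-6-[3,4-bis(tert-butyldimethylsilyloxy)phenyl]-3-[4-(tert-butyldimethylsilyloxy)-3,5-dimethoxyphenyl]-1H,3H-furo[3,4-c]furan-1-one | COc1cc([C@H]2OC(=O)c3c(-c4ccc(O[Si](C)(C)C(C)(C)C)c(O[Si](C)(C)C(C)(C)C)c4)occ32)cc(OC)c1O[Si](C)(C)C(C)(C)C | intermediate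
15 | (3S,3aS,6S,6aR)-6-[3,4-bis(tert-butyldimethylsilyloxy)phenyl]-3-[4-(tert-butyldimethylsilyloxy)-3,5-dimethoxyphenyl]tetrahydro-1H,3H-furo[3,4-c]furan-1-one | COc1cc([C@H]2OC(=O)[C@@H]3[C@H]2CO[C@@H]3c2ccc(O[Si](C)(C)C(C)(C)C)c(O[Si](C)(C)C(C)(C)C)c2)cc(OC)c1O[Si](C)(C)C(C)(C)C | intermediate
16 | (3S,3aS,6S,6aR)-6-(3,4-dihydroxyphenyl)-3-(4-hydroxy-3,5-dimethoxyphenyl)tetrahydro-1H,3H-furo[3,4-c]furan-1-one | COc1cc([C@H]2OC(=O)[C@@H]3[C@H]2CO[C@@H]3c2ccc(O)c(O)c2)cc(OC)c1O | target

**Step count**

Total: 8 steps. Longest linear sequence: 6 steps (1, 3, 4, 6, 7, 8 from compound 1).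

**Steps most likely to fail**

Step 7 (key step). The saturation may stop after one equivalent of hydrogen at the push–pull dihydrofuran, and forcing it may bring on hydrogenolysis of the benzylic C3–O bond or saturation of an arene. The fallback splits the dearomatization into two reductions of different type. It sets out from 14: one equivalent of H2 over Rh/Al2O3 at 1 bar should reduce only the C3a=C4 bond, from the face anti to the C3 aryl, and give (3S,3aS)-6-[3,4-bis(tert-butyldimethylsilyloxy)phenyl]-3-[4-(tert-butyldimethylsilyloxy)-3,5-dimethoxyphenyl]-3a,4-dihydro-1H,3H-furo[3,4-c]furan-1-one F1. Copper hydride conjugate reduction of F1 (Cu(OAc)2, 1,2-bis(diphenylphosphino)benzene, PMHS, t-BuOH, toluene, rt) should then deliver hydride to C6 on the convex face, and protonation of the enolate at C6a can only give the cis ring fusion. The fallback comes back to the route at 15.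

Step 6. The amide base may deprotonate at the wrong site (C4–H, or the benzylic C3–H with erosion of enantiopurity) or open the strained lactone. The fallback attaches the catechol ring before the stereocentre exists; it sets out from 1 and 11.
- Direct C–H arylation of excess 1 with 11 (Pd(OAc)2, KOAc, DMA, 110 °C) should give dimethyl 2-[3,4-bis(tert-butyldimethylsilyloxy)phenyl]furan-3,4-dicarboxylate F2, the two alpha positions of 1 being equivalent.
- Monohydrolysis of the ester remote from the aryl group (aq NaOH, THF, 0 °C) should give 5-[3,4-bis(tert-butyldimethylsilyloxy)phenyl]-4-(methoxycarbonyl)furan-3-carboxylic acid F3.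
- Oxalyl chloride should give methyl 2-[3,4-bis(tert-butyldimethylsilyloxy)phenyl]-4-(chlorocarbonyl)furan-3-carboxylate F4, which is coupled with arylzinc 6 as in step 3 to give methyl 2-[3,4-bis(tert-butyldimethylsilyloxy)phenyl]-4-[4-(tert-butyldimethylsilyloxy)-3,5-dimethoxybenzoyl]furan-3-carboxylate F5.
- Transfer hydrogenation as in step 4 should give methyl 2-[3,4-bis(tert-butyldimethylsilyloxy)phenyl]-4-[(R)-[4-(tert-butyldimethylsilyloxy)-3,5-dimethoxyphenyl](hydroxy)methyl]furan-3-carboxylate F6, which lactonizes.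

The fallback comes back to the route at 14.

Step 4. The catalyst may discriminate poorly between the two aryl-type groups on the ketone, giving low enantiomeric purity at the one centre that controls all others. The fallback sets the centre by enantioselective aryl transfer to an aldehyde. It sets out from 2 and 4: acid 2 is converted into its chloride 5 as in step 3 and reduced with LiAlH(OtBu)3 (THF, −78 °C) to methyl 4-formylfuran-3-carboxylate F7. Bromide 4 is converted by Miyaura borylation (B2pin2, Pd(dppf)Cl2, KOAc, dioxane, 80 °C) into 2-[4-(tert-butyldimethylsilyloxy)-3,5-dimethoxyphenyl]-4,4,5,5-tetramethyl-1,3,2-dioxaborolane F8. Rhodium(I)/chiral diene-catalysed 1,2-addition of F8 to F7 (K3PO4, toluene/H2O), as known for 2-formylbenzoates giving 3-arylphthalides, should give hydroxy ester 8, which lactonizes. The fallback comes back to the route at 9.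

**Further compounds**

F1 | step 7 | (3S,3aS)-6-[3,4-bis(tert-butyldimethylsilyloxy)phenyl]-3-[4-(tert-butyldimethylsilyloxy)-3,5-dimethoxyphenyl]-3a,4-dihydro-1H,3H-furo[3,4-c]furan-1-one | COc1cc([C@H]2OC(=O)C3=C(c4ccc(O[Si](C)(C)C(C)(C)C)c(O[Si](C)(C)C(C)(C)C)c4)OC[C@H]32)cc(OC)c1O[Si](C)(C)C(C)(C)C
F2 | step 6 | dimethyl 2-[3,4-bis(tert-butyldimethylsilyloxy)phenyl]furan-3,4-dicarboxylate | COC(=O)c1coc(-c2ccc(O[Si](C)(C)C(C)(C)C)c(O[Si](C)(C)C(C)(C)C)c2)c1C(=O)OC
F3 | step 6 | 5-[3,4-bis(tert-butyldimethylsilyloxy)phenyl]-4-(methoxycarbonyl)furan-3-carboxylic acid | OC(=O)c1coc(-c2ccc(O[Si](C)(C)C(C)(C)C)c(O[Si](C)(C)C(C)(C)C)c2)c1C(=O)OC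
F4 | step 6 | methyl 2-[3,4-bis(tert-butyldimethylsilyloxy)phenyl]-4-(chlorocarbonyl)furan-3-carboxylate | ClC(=O)c1coc(-c2ccc(O[Si](C)(C)C(C)(C)C)c(O[Si](C)(C)C(C)(C)C)c2)c1C(=O)OC
F5 | step 6 | methyl 2-[3,4-bis(tert-butyldimethylsilyloxy)phenyl]-4-[4-(tert-butyldimethylsilyloxy)-3,5-dimethoxybenzoyl]furan-3-carboxylate | COC(=O)c1c(C(=O)c2cc(OC)c(O[Si](C)(C)C(C)(C)C)c(OC)c2)coc1-c1ccc(O[Si](C)(C)C(C)(C)C)c(O[Si](C)(C)C(C)(C)C)c1
F6 | step 6 | methyl 2-[3,4-bis(tert-butyldimethylsilyloxy)phenyl]-4-[(R)-[4-(tert-butyldimethylsilyloxy)-3,5-dimethoxyphenyl](hydroxy)methyl]furan-3-carboxylate | COC(=O)c1c([C@H](O)c2cc(OC)c(O[Si](C)(C)C(C)(C)C)c(OC)c2)coc1-c1ccc(O[Si](C)(C)C(C)(C)C)c(O[Si](C)(C)C(C)(C)C)c1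
F7 | step 4 | methyl 4-formylfuran-3-carboxylate | COC(=O)c1cocc1C=O
F8 | step 4 | 2-[4-(tert-butyldimethylsilyloxy)-3,5-dimethoxyphenyl]-4,4,5,5-tetramethyl-1,3,2-dioxaborolane | COc1cc(B2OC(C)(C)C(C)(C)O2)cc(OC)c1O[Si](C)(C)C(C)(C)C
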